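## Structural features

The target is a halimane diterpenoid. Ring A (C1–C5, C10) and ring B (C5–C10) share the tetrasubstituted C5=C10 double bond, C4 carries a gem-dimethyl group, and a five-carbon chain (C11–C15, with methyl C16 on C13) hangs from C9. Ring B holds four contiguous stereocentres: C6 (free OH, S), C7 (OAc, R), C8 (CH3, S) and the quaternary C9 (CH3 and chain, R). O6, O7 and the C9 methyl C20 lie on one face; the C8 methyl C17 and the chain lie on the other. The fifth stereocentre, the tertiary allylic alcohol C13 (S) with its vinyl group, is two methylene groups away from the ring and must be set by a reagent. Fragile points are the allylic C6 hydroxyl beside the electron-rich C5=C10 bond (ionisation), the cis hydroxy acetate (acyl migration under base) and the tertiary allylic alcohol (acid-promoted allylic shift or dehydration). The real difficulty is the quaternary C9, wedged between the tetrasubstituted alkene and the tertiary C8, together with the correct sense at four adjacent centres and two neighbouring oxygens that must end up differently substituted. The key step exploits the fact that ring B, with C5=C10 kept and cis oxygens on C6 and C7, is the oxidation pattern of an arene cis-dihydrodiol: in the corresponding tetralin C6–C7 is the only unsubstituted aromatic edge, and the diene left after dihydroxylation already carries C17 on C8 and the chain carbon C11 on C9. The C7 oxygen of that diol can pass its configuration to C9 by an allylic shift that consumes it, so the C7 oxygen of the target is put back later from the face of O6.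

## Logic of the disconnections

**28 to 27 to 26.** The acyl C–O bond at O7 is cut last, because an acetate neither survives organolithium chemistry nor stays in place next to a free cis hydroxyl under base. Behind 27 stands 26, in which O6 and O7 are tied in one ketal. The gain is a single protecting group for both ring oxygens. The demand is site-selective acylation of O7 in the presence of O6 and O13, and a ketal cleavage mild enough for the tertiary allylic alcohol.

**26 to 20 and 22.** The C12–C13 bond is cut, with the C13–O bond made in the same operation. C13 is too far from the ring for substrate control, so its configuration is carried in by 22 from the chiral pool. The chain then shrinks to a primary boronic ester. The forward step must be a stereospecific 1,2-metallate shift that takes place at the α-carbon of the allyl unit.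

**20 to 16 (through 19, 18, 17).** Only functional groups change here: C12–B comes from C12–I and C12–O, and the ring diol is masked. These steps are kept together so that the vinyl group arrives only after the ring alkene chemistry is finished. The demand is orthogonality of the silyl ether and the ketal.

**16 to 13 (through 15, 14).** The C8–H bond and the C7–O bond are cut. Both are delivered from the face of O6: oxygen by hydroxyl-directed epoxidation, then hydrogen by hydroxyl-directed hydrogenation after the epoxide has been turned into the exocyclic allylic alcohol. This removes two stereocentres and leaves a 1,4-diene with one carbinol. The demand is chemoselectivity for the trisubstituted C7=C8 bond over C5=C10.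

**13 to 12 to 11.** The C9–C20 bond is cut. O7 is the only stereocentre that can reach C9 suprafacially, so it is used as a leaving group that directs the incoming methyl to its own face. The quaternary centre disappears and the cis-dienediol returns. The demand is γ-selective, syn allylic substitution and a clean distinction between O7 and O6.

**11 to 10 to 9.** The C6–O and C7–O bonds are cut together; this is the key disconnection. All ring stereochemistry vanishes and a flat tetralin remains. The demand is an oxygenase that accepts the tetrasubstituted ring and chooses the right face.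

**9 to 6 and 7.** The C9–C11 bond is cut, between an aryl anion and a two-carbon electrophile. The gain is a simple aryl bromide. The demand is a hindered aryllithium that still opens the epoxide.

**6 to 5.** The aryl C5–C4 bond is cut, as a cationic cycloalkylation. The bromine blocks one ortho position, so only one ring closure is possible.

**5 to 2 and 3; 2 to 1.** The C1–C2 bond (benzylic carbon to the prenyl unit) is cut, then the benzylic C–Br bond. This leads to two bulk chemicals. The demand is coupling at the primary carbon of the allylic bromide.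

## Other disconnections considered

**Alternative 1:** The cut goes through C4–C5 and C9–C10, with C9–C20 traced back to a methyl shift, and opens the bicycle to geranylgeranyl diphosphate A1. In the forward step a class 2 diterpene cyclase of the syn series protonates the terminal alkene, closes both rings, moves hydride from C9 to C8 and methyl from C10 to C9, and removes the C5 proton to give the diphosphate A2.
- In its favour: one step builds both rings, the C5=C10 bond and the C8/C9 pair with C17 and C20 trans. For the carbon skeleton this is better than the chosen plan in step economy.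
- Against it here: A2 has no oxygen at C6, C7 or C13. The diphosphate would have to be transposed to the tertiary (13S) alcohol, C6 (allylic) and C7 (unactivated) would need face-selective hydroxylation, and O7 would still have to be acetylated selectively.
- Comparison: both plans depend on an enzyme whose selectivity has to be found, so on that point they are equal. The chosen plan brings O6 and O7 in with its key step and builds the skeleton by ordinary chemistry. Alternative 1 builds the skeleton at once and leaves the harder oxidation problem for the end.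

**Alternative 2:** The cut is the C5–C6 bond. In the forward step the acid chloride A3, activated by a Lewis acid, is attacked by C5 of the ring A alkene; the tertiary C10 cation loses the C5 proton and gives the enone A4.
- In its favour: this is well-precedented cationic chemistry with no new method, which makes it better than the chosen plan on precedent. C6 arrives as a ketone next to C7, so O7 could come by enolate oxidation and O6 by reduction.
- Against it here: the key step creates no stereocentre. The vicinal C8/C9 pair, including the quaternary carbon, must be built beforehand in an open chain. The one-carbon arm at C9 needs homologation. The C10 cation can also lose a proton towards C1 or take up chloride, and the cis-6,7-diol needs two more stereoselective steps.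
- Comparison: the mechanism is safer, but the stereochemical load is moved to the synthesis of A3, and the route is expected to be longer overall.

**Alternative 3:** The cut is the C8–C9 bond. In the forward step the six-membered lactone A5 (carbonyl C11, ring oxygen on C6, E-propenyl on C6) is enolised and O-silylated, and rearranges [3,3] through a boat transition state to the acid A6, closing ring B as the 5(10),6-diene.
- In its favour: one suprafacial shift transfers the C6 carbinol configuration to C8 and C9 together. Setting the tertiary and quaternary pair at once is better than the chosen plan, which needs separate steps for C9 and C8. The C6=C7 bond left in A6 is the right place for a cis-dihydroxylation anti to C17, which would put both oxygens on the face of C20 by a standard reaction; on that point it is the equal of the chosen plan.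
- Against it here: the C6 stereocentre is consumed, so the face of the later dihydroxylation rests on substrate bias alone. A5 needs its own asymmetric synthesis, enolisation next to the tetrasubstituted alkene is hindered, and the C11 carboxyl must be homologated by one carbon.
- Comparison: the mechanism is fully precedented and stereospecific; the step count is probably similar to the chosen plan once A5 and the homologation are included.

Key step: step 5

Remark on numbering: halimane locants are used throughout (C1–C4 with C5 and C10 in ring A, C5–C10 in ring B, C11–C16 in the chain, C17 on C8, C18 and C19 on C4, C20 on C9); the target is (6S,7R,8S,9R,13S).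

Assumption on the chemistry: an oxygenase variant with the required facial sense is taken to be accessible by screening of active-site mutants. The substrate of step 5 is kept as the free primary alcohol, which leaves three hydroxyls of clearly different reactivity in 10.

## Route

Step 1
Reactants: 1 2-bromo-1,3-dimethylbenzene
Product: 2 2-bromo-1-(bromomethyl)-3-methylbenzene
Conditions: NBS (0.9 equiv), AIBN (cat.), PhCF3, 80 °C
Reagents that add atoms: N-bromosuccinimide, O=C1CCC(=O)N1Br
Why: Wohl–Ziegler radical bromination of one of two equivalent benzylic methyl groups; a slight deficit of NBS should keep dibromination low, and unreacted 1 is recovered by distillation.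

Step 2
Reactants: 2 2-bromo-1-(bromomethyl)-3-methylbenzene; 3 1-bromo-3-methylbut-2-ene (prenyl bromide)
Product: 5 2-bromo-1-methyl-3-(4-methylpent-3-en-1-yl)benzene, via benzylic Grignard reagent 4 (not isolated)
Conditions: Mg, Et2O, 0 °C (slow addition of 2); then 3, Li2CuCl4 (3 mol%), THF, −20 → 0 °C
Reagents that add atoms: none
Why: Magnesium inserts into the benzylic C–Br bond much faster than into the aryl C–Br bond, and the copper-catalysed (Kochi-type) Grignard–allylic bromide coupling should take place at the unhindered primary carbon of the prenyl unit; slow addition limits Wurtz homocoupling.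

Step 3
Reactants: 5 2-bromo-1-methyl-3-(4-methylpent-3-en-1-yl)benzene
Product: 6 5-bromo-1,1,6-trimethyl-1,2,3,4-tetrahydronaphthalene
Conditions: MeSO3H, CH2Cl2, 0 → 23 °C
Reagents that add atoms: none
Why: Friedel–Crafts cycloalkylation: protonation of the trisubstituted alkene gives a tertiary cation that closes the six-membered ring at the only free position ortho to the chain, which is para to the methyl group and meta to bromine; the bromine blocks the other ortho position.

Step 4
Reactants: 6 5-bromo-1,1,6-trimethyl-1,2,3,4-tetrahydronaphthalene; 7 oxirane (ethylene oxide)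
Product: 9 2-(2,5,5-trimethyl-5,6,7,8-tetrahydronaphthalen-1-yl)ethan-1-ol, via aryllithium 8 (not isolated)
Conditions: n-BuLi, THF, −78 °C; then 7, −78 → 23 °C; then H2O
Reagents that add atoms: none
Why: Bromine–lithium exchange followed by epoxide opening with the aryllithium, a standard hydroxyethylation that also serves for 2,6-disubstituted aryllithiums.

Step 5
Reactants: 9 2-(2,5,5-trimethyl-5,6,7,8-tetrahydronaphthalen-1-yl)ethan-1-ol
Product: 10 (1S,2R)-4-(2-hydroxyethyl)-3,8,8-trimethyl-1,2,5,6,7,8-hexahydronaphthalene-1,2-diol (halimane locants 6S,7R; cis-diol)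
Conditions: E. coli resting cells co-expressing an engineered toluene dioxygenase (TodC1C2 active-site variant with ferredoxin TodB and reductase TodA) and glucose dehydrogenase; D-glucose; air; phosphate buffer pH 7.4; 30 °C; extraction at pH 8
Reagents that add atoms: dioxygen, O=O
Why: Proposed new method: the oxygenase component, reduced by NADH through its reductase and ferredoxin, binds O2 at the mononuclear nonheme iron beside the Rieske cluster and transfers both oxygen atoms to one face of the C6–C7 edge, so the two C–O bonds form cis in one dearomatizing event. The closest known reaction type is the cis-dihydroxylation of alkylbenzenes by toluene dioxygenase and of the aromatic ring of tetralin by tetralin dioxygenase; a 1,2,3,4-tetrasubstituted tetralin of this size has not been shown as a substrate, which is why a variant with an enlarged pocket is asked for. No ring is closed, so no mode of closure has to be considered. Regioselectivity follows from the substrate: C6–C7 is the only edge with two hydrogens, and every other edge contains a fully substituted aromatic carbon. Both new stereocentres, C6 (S) and C7 (R), are set by the enzyme alone, through the orientation in which the arene is held over the iron: the sense is that of toluene cis-dihydrodiol if the C8 methyl takes the place of the toluene methyl, and the opposite if the ring A flank does, so enantioface selection has to be secured by the choice of variant and checked on 10. The step also needs chemoselectivity for ring dioxygenation over benzylic monooxygenation at C1, C11 and C17, which has to be part of the screen. The diene that remains has the C5=C10 bond in place and carries C17 and C11 on the C8=C9 bond.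

Step 6
Reactants: 10 (1S,2R)-4-(2-hydroxyethyl)-3,8,8-trimethyl-1,2,5,6,7,8-hexahydronaphthalene-1,2-diol
Product: 11 (1S,2R)-4-[2-(tert-butyldiphenylsilyloxy)ethyl]-3,8,8-trimethyl-1,2,5,6,7,8-hexahydronaphthalene-1,2-diol
Conditions: TBDPSCl (1.05 equiv), imidazole, DMF, −20 → 0 °C
Reagents that add atoms: tert-butyl(chloro)diphenylsilane, CC(C)(C)[Si](Cl)(c1ccccc1)c1ccccc1
Why: Selective silylation of the primary hydroxyl by a bulky silyl chloride; the imidazole-buffered medium avoids the acid-triggered dehydration of the dienediol to a phenol.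

Step 7
Reactants: 11 (1S,2R)-4-[2-(tert-butyldiphenylsilyloxy)ethyl]-3,8,8-trimethyl-1,2,5,6,7,8-hexahydronaphthalene-1,2-diol
Product: 12 (1S,2R)-4-[2-(tert-butyldiphenylsilyloxy)ethyl]-1-hydroxy-3,8,8-trimethyl-1,2,5,6,7,8-hexahydronaphthalen-2-yl N-phenylcarbamate (carbamate on O7)
Conditions: PhNCO (1.05 equiv), pyridine, CH2Cl2, −20 → 0 °C
Reagents that add atoms: phenyl isocyanate, O=C=Nc1ccccc1
Why: Addition of an alcohol to an isocyanate (carbamoylation); O7 is pseudoequatorial and flanked only by the C8 methyl, whereas O6 is pseudoaxial and crowded by the C4 gem-dimethyl group, so mono-carbamoylation should occur at O7.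

Step 8
Reactants: 12 (1S,2R)-4-[2-(tert-butyldiphenylsilyloxy)ethyl]-1-hydroxy-3,8,8-trimethyl-1,2,5,6,7,8-hexahydronaphthalen-2-yl N-phenylcarbamate
Product: 13 (1R,4R)-4-[2-(tert-butyldiphenylsilyloxy)ethyl]-3,4,8,8-tetramethyl-1,4,5,6,7,8-hexahydronaphthalen-1-ol (halimane locants 6R,9R; C20 cis to O6)
Conditions: MeLi (2.1 equiv), THF, −78 → 0 °C; CuI (1.1 equiv), 0 °C; MeLi (1.1 equiv), 0 → 23 °C; then H2O
Reagents that add atoms: methyllithium, [Li]C
Why: Carbamate-directed syn-SN2′ allylic substitution (Gallina–Goering protocol): copper held on the deprotonated carbamate nitrogen delivers methyl to C9, the γ-terminus of the C8=C9 bond, on the face from which O7 departs. C20 therefore ends up cis to O6 and the chain trans, the double bond moves to C7=C8, and the quaternary centre is set by chirality transfer from C7.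

Step 9
Reactants: 13 (1R,4R)-4-[2-(tert-butyldiphenylsilyloxy)ethyl]-3,4,8,8-tetramethyl-1,4,5,6,7,8-hexahydronaphthalen-1-ol
Product: 14 (1S,2S,3R,4S)-4-[2-(tert-butyldiphenylsilyloxy)ethyl]-2,3-epoxy-3,4,8,8-tetramethyl-1,2,3,4,5,6,7,8-octahydronaphthalen-1-ol (7,8-epoxide, oxygen cis to the C6 hydroxyl)
Conditions: VO(acac)2 (5 mol%), t-BuOOH, CH2Cl2, 0 °C
Reagents that add atoms: tert-butyl hydroperoxide, CC(C)(C)OO
Why: Hydroxyl-directed vanadium-catalysed epoxidation: the alkoxide-bound peroxo-vanadium species delivers oxygen on the face of O6, and the trisubstituted C7=C8 bond should react in preference to C5=C10, which is shielded on both faces by the quaternary C4 and C9.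

Step 10
Reactants: 14 (1S,2S,3R,4S)-4-[2-(tert-butyldiphenylsilyloxy)ethyl]-2,3-epoxy-3,4,8,8-tetramethyl-1,2,3,4,5,6,7,8-octahydronaphthalen-1-ol
Product: 15 (1S,2R,4S)-4-[2-(tert-butyldiphenylsilyloxy)ethyl]-4,8,8-trimethyl-3-methylidene-1,2,3,4,5,6,7,8-octahydronaphthalene-1,2-diol
Conditions: LiN(iPr)2 (4 equiv), Et2O, 0 → 23 °C; then H2O
Reagents that add atoms: none
Why: Base-promoted isomerisation of an epoxide to an allylic alcohol by syn β-elimination; the only β-hydrogens that can reach the epoxide oxygen are those of the C17 methyl, so the C8–O bond breaks, the C7–O bond keeps its configuration, and the exocyclic C8=C17 alkene forms.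

Step 11
Reactants: 15 (1S,2R,4S)-4-[2-(tert-butyldiphenylsilyloxy)ethyl]-4,8,8-trimethyl-3-methylidene-1,2,3,4,5,6,7,8-octahydronaphthalene-1,2-diol
Product: 16 (1S,2R,3S,4R)-4-[2-(tert-butyldiphenylsilyloxy)ethyl]-3,4,8,8-tetramethyl-1,2,3,4,5,6,7,8-octahydronaphthalene-1,2-diol
Conditions: [Ir(cod)(PCy3)(py)]PF6 (5 mol%), H2 (1 atm), CH2Cl2, 0 → 23 °C
Reagents that add atoms: none
Why: Hydroxyl-directed homogeneous hydrogenation: iridium bound to the C7 (and C6) hydroxyl adds hydrogen to the 1,1-disubstituted exocyclic alkene from the oxygen-bearing face, which places H8 cis to O7 and C17 trans to it (8S); the hindered tetrasubstituted C5=C10 bond should remain.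

Step 12
Reactants: 16 (1S,2R,3S,4R)-4-[2-(tert-butyldiphenylsilyloxy)ethyl]-3,4,8,8-tetramethyl-1,2,3,4,5,6,7,8-octahydronaphthalene-1,2-diol
Product: 17 tert-butyl{2-[(1R,2S,3R,4S)-3,4-(isopropylidenedioxy)-1,2,5,5-tetramethyl-1,2,3,4,5,6,7,8-octahydronaphthalen-1-yl]ethoxy}diphenylsilane (6,7-acetonide of 16)
Conditions: 2-methoxypropene, PPTS (cat.), CH2Cl2, 0 °C
Reagents that add atoms: 2-methoxypropene, COC(C)=C
Why: Acetalisation of the cis-1,2-diol under very mild acid catalysis gives the cis-fused dioxolane, which masks both ring hydroxyls for the organolithium chemistry of the chain.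

Step 13
Reactants: 17 tert-butyl{2-[(1R,2S,3R,4S)-3,4-(isopropylidenedioxy)-1,2,5,5-tetramethyl-1,2,3,4,5,6,7,8-octahydronaphthalen-1-yl]ethoxy}diphenylsilane
Product: 18 2-[(1R,2S,3R,4S)-3,4-(isopropylidenedioxy)-1,2,5,5-tetramethyl-1,2,3,4,5,6,7,8-octahydronaphthalen-1-yl]ethan-1-ol
Conditions: TBAF, THF, 0 → 23 °C
Reagents that add atoms: none
Why: Fluoride-induced cleavage of the silyl ether; the acetonide is inert to fluoride.

Step 14
Reactants: 18 2-[(1R,2S,3R,4S)-3,4-(isopropylidenedioxy)-1,2,5,5-tetramethyl-1,2,3,4,5,6,7,8-octahydronaphthalen-1-yl]ethan-1-ol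
Product: 19 (1R,2S,3R,4S)-1-(2-iodoethyl)-3,4-(isopropylidenedioxy)-1,2,5,5-tetramethyl-1,2,3,4,5,6,7,8-octahydronaphthalene
Conditions: I2, PPh3, imidazole, CH2Cl2, 0 °C
Reagents that add atoms: iodine, II
Why: Appel-type iodination of a primary alcohol (SN2 at C12 through the alkoxyphosphonium salt); imidazole keeps the medium basic for the acetonide.

Step 15
Reactants: 19 (1R,2S,3R,4S)-1-(2-iodoethyl)-3,4-(isopropylidenedioxy)-1,2,5,5-tetramethyl-1,2,3,4,5,6,7,8-octahydronaphthalene
Product: 20 2-{2-[(1R,2S,3R,4S)-3,4-(isopropylidenedioxy)-1,2,5,5-tetramethyl-1,2,3,4,5,6,7,8-octahydronaphthalen-1-yl]ethyl}-4,4,5,5-tetramethyl-1,3,2-dioxaborolane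
Conditions: B2pin2, CuI (10 mol%), PPh3 (13 mol%), LiOMe, DMF, 23 °C
Reagents that add atoms: bis(pinacolato)diboron, CC1(C)OB(OC1(C)C)B1OC(C)(C)C(C)(C)O1
Why: Copper-catalysed borylation of a primary alkyl iodide by a boryl-copper species formed from B2pin2 and LiOMe; the acetonide and the hindered alkene are not affected.

Step 16
Reactants: 21 (R)-but-3-en-2-ol
Product: 22 (R)-but-3-en-2-yl N,N-diisopropylcarbamate
Conditions: i-Pr2NCOCl, Et3N, CH2Cl2, reflux
Reagents that add atoms: N,N-diisopropylcarbamoyl chloride, CC(C)N(C(C)C)C(Cl)=O
Why: O-Carbamoylation of the secondary allylic alcohol; the stereocentre is not involved.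

Step 17
Reactants: 22 (R)-but-3-en-2-yl N,N-diisopropylcarbamate; 20 2-{2-[(1R,2S,3R,4S)-3,4-(isopropylidenedioxy)-1,2,5,5-tetramethyl-1,2,3,4,5,6,7,8-octahydronaphthalen-1-yl]ethyl}-4,4,5,5-tetramethyl-1,3,2-dioxaborolane
Product: 26 (3S)-5-[(1R,2S,3R,4S)-3,4-(isopropylidenedioxy)-1,2,5,5-tetramethyl-1,2,3,4,5,6,7,8-octahydronaphthalen-1-yl]-3-methylpent-1-en-3-ol, via lithiated carbamate 23 (not isolated), via boronate complex 24 (not isolated), via tertiary boronic ester 25 (not isolated)
Conditions: 22 (1.3 equiv), s-BuLi, TMEDA, Et2O, −78 °C; then 20, −78 → 23 °C; then NaOH, H2O2, THF, 0 °C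
Reagents that add atoms: hydrogen peroxide, OO
Why: Lithiation–borylation (Hoppe-type deprotonation, then 1,2-metallate rearrangement): the α-oxygenated allyllithium forms with retention and adds to boron of 20 at its α-carbon with retention. The C12 alkyl group then migrates from boron to carbon anti to the departing carbamate, and oxidation replaces boron by hydroxyl with retention, so (R)-21 should give the (13S) tertiary allylic alcohol.

Step 18
Reactants: 26 (3S)-5-[(1R,2S,3R,4S)-3,4-(isopropylidenedioxy)-1,2,5,5-tetramethyl-1,2,3,4,5,6,7,8-octahydronaphthalen-1-yl]-3-methylpent-1-en-3-ol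
Product: 27 (1S,2R,3S,4R)-4-[(3S)-3-hydroxy-3-methylpent-4-en-1-yl]-3,4,8,8-tetramethyl-1,2,3,4,5,6,7,8-octahydronaphthalene-1,2-diol
Conditions: AcOH–H2O–THF (3:1:1), 35 °C
Reagents that add atoms: none
Why: Acid hydrolysis of the dioxolane; dilute acetic acid is weak enough to leave the tertiary allylic alcohol and the allylic C6 hydroxyl in place.

Step 19
Reactants: 27 (1S,2R,3S,4R)-4-[(3S)-3-hydroxy-3-methylpent-4-en-1-yl]-3,4,8,8-tetramethyl-1,2,3,4,5,6,7,8-octahydronaphthalene-1,2-diol
Product: 28 (1S,2R,3S,4R)-1-hydroxy-4-[(3S)-3-hydroxy-3-methylpent-4-en-1-yl]-3,4,8,8-tetramethyl-1,2,3,4,5,6,7,8-octahydronaphthalen-2-yl acetate (CNP0126002.2)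
Conditions: Ac2O (1.1 equiv), pyridine, CH2Cl2, 0 °C
Reagents that add atoms: acetic anhydride, CC(=O)OC(C)=O
Why: Site-selective acylation: in the preferred half-chair the C7 hydroxyl is equatorial and open, the C6 hydroxyl is pseudoaxial and pressed against the C4 gem-dimethyl group, and the tertiary C13 hydroxyl does not react without an acyl-transfer catalyst.

## Compound list

1 | 2-bromo-1,3-dimethylbenzene | Cc1cccc(C)c1Br | starting material
2 | 2-bromo-1-(bromomethyl)-3-methylbenzene | Cc1cccc(CBr)c1Br | intermediate
3 | 1-bromo-3-methylbut-2-ene (prenyl bromide) | CC(C)=CCBr | starting material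
4 | (2-bromo-3-methylbenzyl)magnesium bromide | Cc1cccc(C[Mg]Br)c1Br | intermediate (not isolated)
5 | 2-bromo-1-methyl-3-(4-methylpent-3-en-1-yl)benzene | Cc1cccc(CCC=C(C)C)c1Br | intermediate
6 | 5-bromo-1,1,6-trimethyl-1,2,3,4-tetrahydronaphthalene | Cc1ccc2c(c1Br)CCCC2(C)C | intermediate
7 | oxirane (ethylene oxide) | C1CO1 | starting material
8 | (2,5,5-trimethyl-5,6,7,8-tetrahydronaphthalen-1-yl)lithium | [Li]c1c(C)ccc2c1CCCC2(C)C | intermediate (not isolated)
9 | 2-(2,5,5-trimethyl-5,6,7,8-tetrahydronaphthalen-1-yl)ethan-1-ol | OCCc1c(C)ccc2c1CCCC2(C)C | intermediate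
10 | (1S,2R)-4-(2-hydroxyethyl)-3,8,8-trimethyl-1,2,5,6,7,8-hexahydronaphthalene-1,2-diol | OCCC1=C(C)[C@@H](O)[C@@H](O)C2=C1CCCC2(C)C | intermediate
11 | (1S,2R)-4-[2-(tert-butyldiphenylsilyloxy)ethyl]-3,8,8-trimethyl-1,2,5,6,7,8-hexahydronaphthalene-1,2-diol | CC(C)(C)[Si](c1ccccc1)(c1ccccc1)OCCC1=C(C)[C@@H](O)[C@@H](O)C2=C1CCCC2(C)C | intermediate
12 | (1S,2R)-4-[2-(tert-butyldiphenylsilyloxy)ethyl]-1-hydroxy-3,8,8-trimethyl-1,2,5,6,7,8-hexahydronaphthalen-2-yl N-phenylcarbamate | CC(C)(C)[Si](c1ccccc1)(c1ccccc1)OCCC1=C(C)[C@@H](OC(=O)Nc2ccccc2)[C@@H](O)C2=C1CCCC2(C)C | intermediate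
13 | (1R,4R)-4-[2-(tert-butyldiphenylsilyloxy)ethyl]-3,4,8,8-tetramethyl-1,4,5,6,7,8-hexahydronaphthalen-1-ol | CC(C)(C)[Si](c1ccccc1)(c1ccccc1)OCC[C@]1(C)C(C)=C[C@@H](O)C2=C1CCCC2(C)C | intermediate
14 | (1S,2S,3R,4S)-4-[2-(tert-butyldiphenylsilyloxy)ethyl]-2,3-epoxy-3,4,8,8-tetramethyl-1,2,3,4,5,6,7,8-octahydronaphthalen-1-ol | CC(C)(C)[Si](c1ccccc1)(c1ccccc1)OCC[C@]1(C)[C@@]2(C)O[C@H]2[C@@H](O)C2=C1CCCC2(C)C | intermediate
15 | (1S,2R,4S)-4-[2-(tert-butyldiphenylsilyloxy)ethyl]-4,8,8-trimethyl-3-methylidene-1,2,3,4,5,6,7,8-octahydronaphthalene-1,2-diol | CC(C)(C)[Si](c1ccccc1)(c1ccccc1)OCC[C@]1(C)C(=C)[C@@H](O)[C@@H](O)C2=C1CCCC2(C)C | intermediate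
16 | (1S,2R,3S,4R)-4-[2-(tert-butyldiphenylsilyloxy)ethyl]-3,4,8,8-tetramethyl-1,2,3,4,5,6,7,8-octahydronaphthalene-1,2-diol | CC(C)(C)[Si](c1ccccc1)(c1ccccc1)OCC[C@]1(C)[C@H](C)[C@@H](O)[C@@H](O)C2=C1CCCC2(C)C | intermediate
17 | tert-butyl{2-[(1R,2S,3R,4S)-3,4-(isopropylidenedioxy)-1,2,5,5-tetramethyl-1,2,3,4,5,6,7,8-octahydronaphthalen-1-yl]ethoxy}diphenylsilane | CC(C)(C)[Si](c1ccccc1)(c1ccccc1)OCC[C@]1(C)[C@H](C)[C@H]2OC(C)(C)O[C@H]2C2=C1CCCC2(C)C | intermediate
18 | 2-[(1R,2S,3R,4S)-3,4-(isopropylidenedioxy)-1,2,5,5-tetramethyl-1,2,3,4,5,6,7,8-octahydronaphthalen-1-yl]ethan-1-ol | OCC[C@]1(C)[C@H](C)[C@H]2OC(C)(C)O[C@H]2C2=C1CCCC2(C)C | intermediate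
19 | (1R,2S,3R,4S)-1-(2-iodoethyl)-3,4-(isopropylidenedioxy)-1,2,5,5-tetramethyl-1,2,3,4,5,6,7,8-octahydronaphthalene | ICC[C@]1(C)[C@H](C)[C@H]2OC(C)(C)O[C@H]2C2=C1CCCC2(C)C | intermediate
20 | 2-{2-[(1R,2S,3R,4S)-3,4-(isopropylidenedioxy)-1,2,5,5-tetramethyl-1,2,3,4,5,6,7,8-octahydronaphthalen-1-yl]ethyl}-4,4,5,5-tetramethyl-1,3,2-dioxaborolane | CC1(C)OB(CC[C@]2(C)[C@H](C)[C@H]3OC(C)(C)O[C@H]3C3=C2CCCC3(C)C)OC1(C)C | intermediate
21 | (R)-but-3-en-2-ol | C=C[C@@H](C)O | starting material
22 | (R)-but-3-en-2-yl N,N-diisopropylcarbamate | C=C[C@@H](C)OC(=O)N(C(C)C)C(C)C | intermediate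
23 | (R)-2-lithiobut-3-en-2-yl N,N-diisopropylcarbamate (lithium in place of the carbinol hydrogen) | C=C[C@](C)([Li])OC(=O)N(C(C)C)C(C)C | intermediate (not isolated)
24 | lithium boronate complex of 20 with 23 (boron in place of lithium) | [Li+].C=C[C@@](C)(OC(=O)N(C(C)C)C(C)C)[B-]1(CC[C@]2(C)[C@H](C)[C@H]3OC(C)(C)O[C@H]3C3=C2CCCC3(C)C)OC(C)(C)C(C)(C)O1 | intermediate (not isolated)
25 | tertiary allylic pinacol boronic ester, boron on C13 (13R by the sequence rule, same spatial arrangement as in 26) | C=C[C@@](C)(B1OC(C)(C)C(C)(C)O1)CC[C@]1(C)[C@H](C)[C@H]2OC(C)(C)O[C@H]2C2=C1CCCC2(C)C | intermediate (not isolated)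
26 | (3S)-5-[(1R,2S,3R,4S)-3,4-(isopropylidenedioxy)-1,2,5,5-tetramethyl-1,2,3,4,5,6,7,8-octahydronaphthalen-1-yl]-3-methylpent-1-en-3-ol | C=C[C@@](C)(O)CC[C@]1(C)[C@H](C)[C@H]2OC(C)(C)O[C@H]2C2=C1CCCC2(C)C | intermediate
27 | (1S,2R,3S,4R)-4-[(3S)-3-hydroxy-3-methylpent-4-en-1-yl]-3,4,8,8-tetramethyl-1,2,3,4,5,6,7,8-octahydronaphthalene-1,2-diol | C=C[C@@](C)(O)CC[C@]1(C)[C@H](C)[C@@H](O)[C@@H](O)C2=C1CCCC2(C)C | intermediate
28 | (1S,2R,3S,4R)-1-hydroxy-4-[(3S)-3-hydroxy-3-methylpent-4-en-1-yl]-3,4,8,8-tetramethyl-1,2,3,4,5,6,7,8-octahydronaphthalen-2-yl acetate | C=C[C@@](C)(O)CC[C@@]1(C)C2=C([C@H](O)[C@H](OC(C)=O)[C@H]1C)C(C)(C)CCC2 | target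

## Step count and least certain steps

Total: 19 steps. Longest linear sequence: 18 steps (steps 1–15 and 17–19); step 16 is a one-step branch.

**Step 5 (key step, proposed new method).** Most likely failures:
- no turnover, because the tetrasubstituted ring with the quaternary C4 does not fit the pocket;
- diversion to benzylic monooxygenation at C1, C11 or C17;
- oxygen delivery to the other face, because the bulkier ring A flank and not the C8 methyl is bound where the toluene methyl sits;
- dehydration of the dienediol to a phenol during isolation.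

The fallback gives up the enzymatic dearomatization and uses a Birch reductive alkylation, which is known chemistry. It sets out from 6 and comes back at 13.
- Bromine–lithium exchange on 6 and carboxylation with CO2 give 2,5,5-trimethyl-5,6,7,8-tetrahydronaphthalene-1-carboxylic acid F1.
- Reduction with Li in NH3/THF and trapping of the carboxylate enolate with MeI (Birch reductive methylation; the ring protonates at the only free para position, C6) gives the racemic 1,4-dihydro acid. It is resolved through its salt with 1-phenylethylamine of the appropriate handedness to (R)-1,2,5,5-tetramethyl-1,4,5,6,7,8-hexahydronaphthalene-1-carboxylic acid F2.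
- Arndt–Eistert homologation follows: the acid chloride with trimethylsilyldiazomethane gives the diazoketone F3, and photochemical Wolff rearrangement in MeOH gives the methyl ester F4.
- Reduction with LiAlH4 gives the primary alcohol F5, which is silylated to the TBDPS ether F6.
- Oxidation of the doubly allylic C6 methylene with CrO3 and 3,5-dimethylpyrazole gives the cross-conjugated dienone F7.
- Reduction with BH3·SMe2 and the (S)-methyl oxazaborolidine (CBS) catalyst, with the fully substituted C5 flank as the large group, should give 13.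

**Step 8.** Most likely failures: methyl transfer without the directing effect (direct substitution at C7, or anti attack at C9 by free cuprate) and sluggish bond formation at the fully substituted C9 of a diene, with loss of the carbamate to aromatized material instead. The fallback is a sigmatropic relay in place of the organocopper one. It sets out from 11 and comes back at 13.
- Alkylation of the more accessible O7 with KH and Bu3SnCH2I gives the (tributylstannyl)methyl ether F8.
- n-BuLi (2.2 equiv, THF, −78 °C) brings about tin–lithium exchange and the Still [2,3]-Wittig rearrangement, which places the hydroxymethyl group on C9 on the face of the departing O7, giving the C20 alcohol F9.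
- Mesylation of the primary neopentyl hydroxyl (MsCl, 2,4,6-collidine, −20 °C) gives the mesylate F10, and LiEt3BH in THF reduces it to the methyl group of 13.

**Step 9.** Most likely failures: loss of chemoselectivity, because both ring alkenes are allylic to O6 and the tetrasubstituted one is the more electron-rich, and over-oxidation of the doubly allylic alcohol to the dienone. The fallback sets C8 first by hydrogenation and brings in O7 through a ketone. It sets out from 13 and comes back at 16.
- Hydroxyl-directed hydrogenation of the trisubstituted C7=C8 bond with [Ir(cod)(PCy3)(py)]PF6 gives the C8-configured alcohol F11.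
- Dess–Martin oxidation gives the enone F12.
- Kinetic enolisation towards C7 (LiN(SiMe3)2) and oxidation with 2-(phenylsulfonyl)-3-phenyloxaziridine, anti to the C8 methyl, gives the α-hydroxy enone F13.
- Reduction with LiB(s-Bu)3H along the equatorial direction should give the axial C6 alcohol cis to O7, that is 16.

**Step 17.** Most likely failures: borylation at the unsubstituted γ-terminus of the lithiated allyl carbamate, and partial loss of configuration of that anion before it is trapped, which would erode the purity at C13. The fallback builds C13 by asymmetric epoxidation. It sets out from 19 and comes back at 26.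
- Displacement of iodide with lithium acetylide–ethylenediamine in DMSO gives the terminal alkyne F14.
- Zirconium-catalysed carboalumination (Me3Al, Cp2ZrCl2) and trapping with paraformaldehyde give the (E)-allylic alcohol F15.
- Sharpless epoxidation with Ti(OiPr)4, L-(+)-diethyl tartrate and t-BuOOH gives the (13S,14S)-epoxy alcohol F16.
- Iodination (I2, PPh3, imidazole) gives the epoxy iodide F17, and zinc dust in ethanol opens it reductively to the vinyl carbinol 26 with the C13–O bond untouched.

**Step 19.** Most likely failures: acylation at O6, or acyl migration between the cis oxygens under the basic conditions. The fallback activates one oxygen through tin. It sets out from 27 and comes back at 28. Bu2SnO in toluene with azeotropic removal of water gives the dibutylstannylene acetal F18, and AcCl at 0 °C acylates the equatorial oxygen O7 of the acetal.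

## Further compounds

F1 | step 5 | 2,5,5-trimethyl-5,6,7,8-tetrahydronaphthalene-1-carboxylic acid | OC(=O)c1c(C)ccc2c1CCCC2(C)C
F2 | step 5 | (R)-1,2,5,5-tetramethyl-1,4,5,6,7,8-hexahydronaphthalene-1-carboxylic acid | OC(=O)[C@]1(C)C(C)=CCC2=C1CCCC2(C)C
F3 | step 5 | 2-diazo-1-[(R)-1,2,5,5-tetramethyl-1,4,5,6,7,8-hexahydronaphthalen-1-yl]ethan-1-one | [N-]=[N+]=CC(=O)[C@]1(C)C(C)=CCC2=C1CCCC2(C)C
F4 | step 5 | methyl 2-[(R)-1,2,5,5-tetramethyl-1,4,5,6,7,8-hexahydronaphthalen-1-yl]acetate | COC(=O)C[C@]1(C)C(C)=CCC2=C1CCCC2(C)C
F5 | step 5 | 2-[(R)-1,2,5,5-tetramethyl-1,4,5,6,7,8-hexahydronaphthalen-1-yl]ethan-1-ol | OCC[C@]1(C)C(C)=CCC2=C1CCCC2(C)C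
F6 | step 5 | tert-butyldiphenyl{2-[(R)-1,2,5,5-tetramethyl-1,4,5,6,7,8-hexahydronaphthalen-1-yl]ethoxy}silane | CC(C)(C)[Si](c1ccccc1)(c1ccccc1)OCC[C@]1(C)C(C)=CCC2=C1CCCC2(C)C
F7 | step 5 | (R)-4-[2-(tert-butyldiphenylsilyloxy)ethyl]-3,4,8,8-tetramethyl-5,6,7,8-tetrahydronaphthalen-1(4H)-one | CC(C)(C)[Si](c1ccccc1)(c1ccccc1)OCC[C@]1(C)C(C)=CC(=O)C2=C1CCCC2(C)C
F8 | step 8 | O7 (tributylstannyl)methyl ether of 11 | CC(C)(C)[Si](c1ccccc1)(c1ccccc1)OCCC1=C(C)[C@@H](OC[Sn](CCCC)(CCCC)CCCC)[C@@H](O)C2=C1CCCC2(C)C
F9 | step 8 | 9-(hydroxymethyl) analogue of 13 (C20 hydroxyl, hydroxymethyl cis to the C6 hydroxyl) | CC(C)(C)[Si](c1ccccc1)(c1ccccc1)OCC[C@]1(CO)C(C)=C[C@@H](O)C2=C1CCCC2(C)C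
F10 | step 8 | C20 methanesulfonate of F9 | CC(C)(C)[Si](c1ccccc1)(c1ccccc1)OCC[C@]1(COS(C)(=O)=O)C(C)=C[C@@H](O)C2=C1CCCC2(C)C
F11 | step 9 | 7,8-dihydro derivative of 13 (H8 cis to O6) | CC(C)(C)[Si](c1ccccc1)(c1ccccc1)OCC[C@]1(C)[C@H](C)C[C@@H](O)C2=C1CCCC2(C)C
F12 | step 9 | C6 ketone of F11 (5(10)-en-6-one) | CC(C)(C)[Si](c1ccccc1)(c1ccccc1)OCC[C@]1(C)[C@H](C)CC(=O)C2=C1CCCC2(C)C
F13 | step 9 | 7-hydroxy derivative of F12 (hydroxyl trans to the C8 methyl) | CC(C)(C)[Si](c1ccccc1)(c1ccccc1)OCC[C@]1(C)[C@H](C)[C@@H](O)C(=O)C2=C1CCCC2(C)C
F14 | step 17 | terminal alkyne from 19 (but-3-yn-1-yl chain on C9) | C#CCC[C@]1(C)[C@H](C)[C@H]2OC(C)(C)O[C@H]2C2=C1CCCC2(C)C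
F15 | step 17 | (E)-allylic alcohol (C13=C14, C15 hydroxyl) | OC/C=C(\C)CC[C@]1(C)[C@H](C)[C@H]2OC(C)(C)O[C@H]2C2=C1CCCC2(C)C
F16 | step 17 | (13S,14S)-13,14-epoxy-15-ol | OC[C@@H]1O[C@@]1(C)CC[C@]1(C)[C@H](C)[C@H]2OC(C)(C)O[C@H]2C2=C1CCCC2(C)C
F17 | step 17 | 15-iodo-13,14-epoxide from F16 | IC[C@@H]1O[C@@]1(C)CC[C@]1(C)[C@H](C)[C@H]2OC(C)(C)O[C@H]2C2=C1CCCC2(C)C
F18 | step 19 | 6,7-O-dibutylstannylene acetal of 27 | C=C[C@@](C)(O)CC[C@]1(C)[C@H](C)[C@H]2O[Sn](CCCC)(CCCC)O[C@H]2C2=C1CCCC2(C)C
A1 | alternative 1 | geranylgeranyl diphosphate | CC(C)=CCC/C(C)=C/CC/C(C)=C/CC/C(C)=C/COP(O)(=O)OP(O)(O)=O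
A2 | alternative 1 | syn-halima-5(10),13E-dien-15-yl diphosphate | OP(=O)(O)OP(=O)(O)OC/C=C(\C)CC[C@@]1(C)C2=C(CC[C@H]1C)C(C)(C)CCC2
A3 | alternative 2 | 4-(6,6-dimethylcyclohex-1-en-1-yl)-3,4-dimethyl-5-(pivaloyloxy)pentanoyl chloride with the C8 and C9 configuration of the target | CC(C)(C)C(=O)OC[C@@](C)(C1=CC(C)(C)CCC1)[C@H](C)CC(Cl)=O
A4 | alternative 2 | bicyclic C6 enone with C11 pivalate | CC(C)(C)C(=O)OC[C@@]1(C)C2=C(C(=O)C[C@H]1C)C(C)(C)CCC2
A5 | alternative 3 | (1S)-4,8,8-trimethyl-1-[(E)-prop-1-en-1-yl]-1,4,5,6,7,8-hexahydro-3H-isochromen-3-one (either epimer at the α-carbon) | C/C=C/[C@@H]1OC(=O)C(C)C2=C1C(C)(C)CCC2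
A6 | alternative 3 | 1,2,5,5-tetramethyl-1,2,5,6,7,8-hexahydronaphthalene-1-carboxylic acid | OC(=O)[C@@]1(C)C2=C(C=C[C@H]1C)C(C)(C)CCC2
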